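## Analysis of the target

Numbering used throughout: C1 is the benzoyl-bearing bridgehead, C2 a ketone, C3 the quaternary carbon shared with the cyclopentane, C4 a ketone, C5 the geranyl-bearing bridgehead, C6 a CH2, C7 a CH, C8 a CMe2, C9 the ketone between C1 and C5, C11 the CH2 on C7, C12 the CH on C3, C13 a CMe2, C14 a CH2 and C15 the CH2 on C3. Ring A is C1–C2–C3–C4–C5–C9, ring B is C1–C9–C5–C6–C7–C8, ring C is C3–C4–C5–C6–C7–C11–C12, ring D is C1–C2–C3–C12–C11–C7–C8 and ring E is C3–C12–C13–C14–C15.

The target is a pentacyclic polyprenylated acylphloroglucinol. A cyclohexane-1,3,5-trione (ring A) is bridged by C6–C7–C8 into a bicyclo[3.3.1]nonane (ring B). C3 and C7 are tied a second time by C12–C11, which gives a homoadamantane cage with the seven-membered rings C and D, and a 2,2-dimethylcyclopentane (ring E) is fused on C3–C12. There are five stereocentres (C1, C3, C5, C7, C12). The cage fixes the relative configuration of C1, C3, C5 and C7, so the only free relationship is that of C12 to the cage, together with the absolute sense. C12–H lies on the C4 side, so ring E is cis-fused to ring D and trans-fused to ring C. C1, C3 and C5 are quaternary, C8 and C13 are quaternary gem-dimethyl carbons, and C1–C8 and C3–C12–C13 are contiguous congested arrays. None of the three ring ketones can enolise, so the β-tricarbonyl array and the triacylmethane at C1 are open to retro-Claisen cleavage by alkoxides. The two trisubstituted alkenes of the geranyl chain exclude late hydrogenation, strong acid and electrophilic halogen. The difficulty is to set C12 absolutely, relay it to C7 and C3, and then close a cage that offers no stabilised enolate as a thermodynamic sink. The strategy rests on ring C: a cycloheptanone (C4) whose C5 carries the carboxyl carbon C9, whose C3 is a free α-methylene, and whose C12 stereocentre next to quaternary C13 faces the C5–C6 bond across a C7=C11 alkene. This is the pattern of the cyclohepta-1,4-diene formed when a 2-siloxyvinyl carbenoid cyclopropanates a diene and the cis-divinylcyclopropane undergoes a Cope rearrangement.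

## Retrosynthetic reasoning

20 is cut first at the exocyclic C1–C(=O)Ph bond, giving cage trione 18 and 19. The triacylmethane is the most nucleophile-sensitive unit and would not survive any of the enolate chemistry needed earlier, so it is made last. The forward step has to generate a carbanion at the bridgehead C1, flanked by C2=O and C9=O, and acylate it on carbon.

18 is cut at C1–C9, which opens rings A and B and leads to tricyclic keto ester 17. The ester carbon C9 on C5 is held directly above C1 across the eight-membered ring. The forward reaction is a transannular Claisen condensation of the C2 ketone enolate, and it must proceed without the help of a final deprotonation.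

17 is cut at the C5–geranyl bond to give β-keto ester 15 and 16. The cut is placed here because, as long as C5 carries hydrogen, base turns the C4/C9 unit into an enolate whose ester carbon cannot act as an acyl donor. That protects C9 during the preceding acylation but must be removed before the C1–C9 closure. At this stage C5 is an ordinary β-keto ester carbon, not a bridgehead, and the bridged frame decides the face of alkylation.

15 is cut at C2–C3, which opens ring D and gives bicyclic β-keto ester 14. In the forward direction the γ-carbon C3 of the β-keto ester dianion attacks the side-chain ester on the face of ring C that carries the C7 chain. This fixes C3 with C15 trans to C13, whichever C3 epimer of 14 is used.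

14 comes from alkene 13 by addition of hydrogen to C7=C11. The alkene must be saturated before the C2–C3 bond is made, since that bond would otherwise create a bridgehead alkene. It must also be saturated before geranyl is introduced. The step sets C7, and the forward reaction has to deliver hydrogen to the face opposite ring E and C13.

13 is cut at C3–C15, which opens ring E and gives chloride 12. The forward step is γ-alkylation of the β-keto ester dianion, a 5-exo closure. It is placed while C7 is still sp2, so that the C2 ester cannot reach C3 and the dianion has only one electrophile.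

12 is the desilylated form of silyl enol ether 11. 11 is cut at C5–C6 and C3–C12 through cis-divinylcyclopropane 10 to diene 6 and siloxyvinyldiazoacetate 9. This is the only disconnection that delivers ring C with C12 set absolutely by a catalyst and with C4, C9 and both side chains at the right oxidation level. It also avoids ever forming the hindered C12–C13 bond, because C13 arrives attached to C12.

6 is cut at C7–C11 into alkenyl triflate 3 and terminal alkene 5. The forward Heck coupling can only give the E-diene, because C13 has no hydrogen. Both halves come from 1: oxidation of its vinyl group and enol triflation give 3 by way of 2, and reduction and chlorination give 5 by way of 4. Both gem-dimethyl quaternary carbons are therefore bought, not made. 9 comes from 7 by diazo transfer (8) and O-silylation.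

## Alternatives that were turned down

Alternative 1: Tethered double C-acylation. The cut is at C4–C5 and C1–C2. The precursor A2 is the silyl enol ether of a 2-geranyl-5,5-dimethylcyclohexanone (ring B) whose C7 carries, through C11, a 2,2-dimethylcyclopentane bearing two acid chloride groups on C3. In the forward step one acid chloride acylates C5, the enol is re-formed towards C1, and the second acylates C1, which closes rings A, C and D at once and gives A1, identical with 18.
- For: three rings close in one operation, and chloride as leaving group makes both C–C bonds irreversible. On this point it is stronger than the alkoxide-releasing Claisen closures of the chosen route.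
- Against: the two acid chlorides of A2 are diastereotopic, and which one attacks C5 decides the configuration at C3. Only a rotatable methylene biases it. A2 also needs C7 and C12 set independently across that methylene, two geminal acid chlorides beside the quaternary C13, and acylium chemistry next to the geranyl alkenes.
- Comparison: the chosen route needs about seven steps from ring C to 18 against one here, but every stereochemical relationship is relayed through a ring from a catalyst-set C12.

Alternative 2: Radical conjugate addition and cycloalkylation to annulate ring E. The cut is at C12–C13 and C3–C15. The precursors are the cycloheptenone ester A4 (ring D with a C3=C12 alkylidene β-keto ester) and the homoallylic tosylate A5. Metal-hydride hydrogen-atom transfer to the alkene of A5 gives the tertiary radical C13, which adds to C12 of A4. The C3 radical is reduced to the enolate, and displacement of the tosylate closes ring E to give A3.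
- For: it forms the most congested bond of the molecule (C12–C13) by a sterically tolerant radical step and sets the quaternary C3 at the same time. The chosen route only avoids that bond by carrying C13 in from 1.
- Against: the C12 configuration relative to C7 would be controlled remotely across a flexible seven-membered ring. The absolute configuration would have to be built into A4 at C7, which has no neighbouring functional handle. The enolate is likely to be protonated before it alkylates, so a second base step would be needed. A3 still lacks rings A, B and C and would need the same Claisen closures plus the C4–C5 bond.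
- Comparison: the chosen route sets C12 by catalyst control and builds ring C, which Alternative 2 leaves for last, in the same step.

Alternative 3: Effenberger annulation. The cut is at C3–C4 and C1–C9. The methyl enol ether A7 of the hydroazulenone (rings D and E, with a chloromethyl group as C6 on C7) is acylated by geranylmalonyl dichloride A8 at C3 and then at C1. This closes ring A and gives A6.
- For: it is convergent, geranyl arrives with the C4–C5–C9 unit, and A6 is an enolisable 1,3-diketone, so the acylation has a thermodynamic sink. The Claisen closures of the chosen route lack this, and Alternative 3 is stronger here.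
- Against: the double acylation must create the quaternary C3 beside C12/C13 and then attack the neopentyl C1, and such annulations are inefficient even on unhindered enol ethers. The geranyl alkene again meets acid chloride and acid. The last closure (C5–C6, closing rings B and C together) is a substitution at a β-branched primary chloride by a delocalised diketone enolate, where O-alkylation and slow displacement are expected. A7 also needs C7 and C12 set without a ring template.
- Comparison: the chosen route forms the C5–C6 bond in the carbenoid step, where it is not a substitution at all, and forms C5–geranyl by a simple β-keto ester alkylation.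

Key step: step 8

Remark on the chemistry (assumption): the sense of induction of Rh2(S-PTAD)4 is taken from the accepted model for donor/acceptor carbenoid cyclopropanation. If 11 is formed with the opposite configuration at C12, Rh2(R-PTAD)4 is used and nothing else changes.

## Route

Step 1
Reactants: 1 methyl 3,3-dimethylpent-4-enoate
Product: 2 methyl 3,3-dimethyl-4-oxopentanoate
Conditions: PdCl2 (10 mol %), CuCl (cat.), O2 (1 atm), DMF/H2O 7:1, rt
Reagents that add atoms: water, O
Why: Wacker oxidation; Markovnikov hydroxypalladation of the monosubstituted alkene gives the methyl ketone, and the neighbouring quaternary carbon slows the reaction but leaves no allylic hydrogen for isomerisation.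

Step 2
Reactants: 2 methyl 3,3-dimethyl-4-oxopentanoate
Product: 3 methyl 3,3-dimethyl-4-{[(trifluoromethyl)sulfonyl]oxy}pent-4-enoate
Conditions: KN(SiMe3)2, THF, −78 °C, added to 2 premixed with Comins' reagent; −78 → −40 °C
Reagents that add atoms: N-(5-chloropyridin-2-yl)-1,1,1-trifluoro-N-[(trifluoromethyl)sulfonyl]methanesulfonamide (Comins' reagent), FC(F)(F)S(=O)(=O)N(c1ccc(Cl)cn1)S(=O)(=O)C(F)(F)F
Why: Enol triflate formation; the ketone can enolise only towards its methyl group and is more acidic than the ester, and trapping the potassium enolate in situ at −78 °C forestalls its intramolecular Claisen attack on the ester.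

Step 3
Reactants: 1 methyl 3,3-dimethylpent-4-enoate
Product: 4 3,3-dimethylpent-4-en-1-ol
Conditions: LiAlH4, Et2O, 0 °C
Reagents that add atoms: none
Why: Hydride reduction of the ester to the primary alcohol; the isolated alkene is inert.

Step 4
Reactants: 4 3,3-dimethylpent-4-en-1-ol
Product: 5 5-chloro-3,3-dimethylpent-1-ene
Conditions: PPh3, CCl4, CH2Cl2, reflux
Reagents that add atoms: carbon tetrachloride, ClC(Cl)(Cl)Cl
Why: Appel chlorination by SN2 displacement of the alkoxyphosphonium ion at an unhindered primary carbon; the chloride is chosen because it survives the palladium and rhodium steps and is still displaced intramolecularly in step 10.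

Step 5
Reactants: 3 methyl 3,3-dimethyl-4-{[(trifluoromethyl)sulfonyl]oxy}pent-4-enoate; 5 5-chloro-3,3-dimethylpent-1-ene (excess)
Product: 6 methyl (5E)-9-chloro-3,3,7,7-tetramethyl-4-methylidenenon-5-enoate
Conditions: Pd(OAc)2 (5 mol %), P(o-tol)3 (10 mol %), Et3N, DMF, 80 °C, sealed tube
Reagents that add atoms: none
Why: Mizoroki–Heck coupling; the alkenylpalladium triflate adds to the terminal alkene with palladium at the internal carbon (steric control by the quaternary neighbour), and syn β-hydride elimination, possible only towards the new bond, gives the E-diene; there is no allylic hydrogen to migrate and the primary chloride does not add oxidatively.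

Step 6
Reactants: 7 methyl acetoacetate
Product: 8 methyl 2-diazo-3-oxobutanoate
Conditions: 4-acetamidobenzenesulfonyl azide, Et3N, MeCN, 0 °C → rt
Reagents that add atoms: 4-acetamidobenzenesulfonyl azide, CC(=O)Nc1ccc(cc1)S(=O)(=O)N=[N+]=[N-]
Why: Regitz diazo transfer to the activated methylene.

Step 7
Reactants: 8 methyl 2-diazo-3-oxobutanoate
Product: 9 methyl 3-[(tert-butyldimethylsilyl)oxy]-2-diazobut-3-enoate
Conditions: TBSOTf, Et3N, CH2Cl2, 0 °C
Reagents that add atoms: tert-butyldimethylsilyl trifluoromethanesulfonate, CC(C)(C)[Si](C)(C)OS(=O)(=O)C(F)(F)F
Why: Soft enolisation and O-silylation of the acetyl group give the 2-siloxyvinyl diazoacetate; the diazo group is untouched.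

Step 8
Reactants: 6 methyl (5E)-9-chloro-3,3,7,7-tetramethyl-4-methylidenenon-5-enoate; 9 methyl 3-[(tert-butyldimethylsilyl)oxy]-2-diazobut-3-enoate (1.5 equiv, slow addition)
Product: 11 methyl (4R)-2-[(tert-butyldimethylsilyl)oxy]-4-(4-chloro-2-methylbutan-2-yl)-6-(4-methoxy-2-methyl-4-oxobutan-2-yl)cyclohepta-1,5-diene-1-carboxylate, via cis-divinylcyclopropane 10 (not isolated)
Conditions: Rh2(S-PTAD)4 (dirhodium tetrakis[(S)-(adamantan-1-yl)(phthalimido)acetate], 1 mol %), hexanes, 0 °C → rt; then 50 °C
Reagents that add atoms: none
Why: The dirhodium tetracarboxylate decomposes 9 to a donor/acceptor (siloxyvinyl/ester) carbenoid, which adds end-on to the unhindered CH2 terminus (C6) of the 1,1-disubstituted alkene of 6 while positive charge builds at the allyl-stabilised C7; the trans-disubstituted C11=C12 alkene is shielded by C13 and is left alone, and 6 has no allylic C–H bond for competing insertion because C8 and C13 are quaternary. Ring closure of the cyclopropane should place the conjugating alkenyl group cis to the siloxyvinyl donor, as is general for dienes, so that cis-divinylcyclopropane 10 forms with C5 and C7 set by the chiral carboxylate ligands. 10 then undergoes a [3,3]-sigmatropic (Cope) shift through the boat transition state with both vinyl groups folded over the three-membered ring; C5–C7 breaks and C3–C12 forms, which closes the seven-membered ring C pericyclically (formal (4+3) cycloaddition). The new stereocentre C12 is controlled by the catalyst-set cyclopropane configuration, relayed through the boat geometry with the E-alkene keeping the tert-alkyl group exo. The closest known reaction type is the enantioselective dirhodium-catalysed tandem cyclopropanation/Cope rearrangement of 2-siloxyvinyldiazoacetates with acyclic dienes. The step needs site selectivity (secured by the steric difference between the two alkenes), cis-divinyl diastereoselectivity (the π-substituent prefers the donor side), enantioselectivity (ligand) and suppression of attack at the vinylogous carbenoid terminus (hydrocarbon solvent, carboxylate catalyst). The product already holds C4 as a silyl enol ether, C9 on C5 and both side chains.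

Step 9
Reactants: 11 the silyl enol ether from step 8
Product: 12 methyl (4R)-4-(4-chloro-2-methylbutan-2-yl)-6-(4-methoxy-2-methyl-4-oxobutan-2-yl)-2-oxocyclohept-5-ene-1-carboxylate (keto/enol mixture, C5 undefined)
Conditions: Bu4NF, AcOH, THF, 0 °C
Reagents that add atoms: none
Why: Buffered fluoride cleaves the O–Si bond and frees the β-keto ester; the skipped C7=C11 alkene cannot move into conjugation under these conditions.

Step 10
Reactants: 12 the chloro β-keto ester from step 9
Product: 13 methyl (8aS)-7-(4-methoxy-2-methyl-4-oxobutan-2-yl)-1,1-dimethyl-4-oxo-1,2,3,3a,4,5,6,8a-octahydroazulene-5-carboxylate (rings C and E; azulene C8a = C12; C3 and C5 epimerisable and undefined)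
Conditions: LiN(iPr)2 (LDA, 2.3 equiv), THF, −78 °C → rt
Reagents that add atoms: none
Why: γ-Alkylation of the β-keto ester dianion; the C3 carbanion displaces the primary chloride C15 in a 5-exo-tet closure of ring E, the side-chain ester cannot reach C3 while C7 is sp2, and the new C3 centre need not be controlled because it is re-enolised in step 12.

Step 11
Reactants: 13 the bicyclic alkene from step 10
Product: 14 methyl (7R,8aS)-7-(4-methoxy-2-methyl-4-oxobutan-2-yl)-1,1-dimethyl-4-oxodecahydroazulene-5-carboxylate (H7 and H12 cis; C3 and C5 undefined)
Conditions: H2 (4 bar), PtO2 (10 mol %), EtOAc, rt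
Reagents that add atoms: none
Why: Heterogeneous syn-hydrogenation of the trisubstituted C7=C11 alkene from the face opposite the cyclopentane and its gem-dimethyl carbon C13, which flank C11; this should set C7 with the C8 chain cis to C13, and the hydrogen-bonded enol of the β-keto ester and the esters are not reduced.

Step 12
Reactants: 14 the saturated bicyclic β-keto ester from step 11
Product: 15 tricyclic diketo ester (rings C, D and E): C3 quaternary and bonded to C2, C4, C12 and C15, ketones at C2 and C4, C5 still CH–CO2Me, C15 trans to C13 on ring C
Conditions: LiN(iPr)2 (LDA, 2.3 equiv), THF, −78 °C → rt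
Reagents that add atoms: none
Why: Intramolecular acylation of the β-keto ester dianion (Claisen condensation at the γ-carbon); the C5 enolate keeps C4 and C9 inert, the C3 carbanion attacks the C2 ester on the only face the C7 tether can reach (which sets C3), and a competing enolate at C1 has no electrophile and can return by proton transfer.

Step 13
Reactants: 15 the tricyclic diketo ester from step 12; 16 geranyl bromide
Product: 17 C5-geranyl tricyclic diketo ester (geranyl on the face turned to the C11–C12 bridge, CO2Me pointing at C1)
Conditions: K2CO3, acetone, 50 °C
Reagents that add atoms: none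
Why: C-Alkylation of the β-keto ester enolate by SN2 at the primary allylic bromide; the face of the C4=C5 enolate that looks at the three-atom bridge is blocked by the transannular C1 methylene, so geranyl should enter from the side of the two-carbon bridge and push the ester towards C1.

Step 14
Reactants: 17 the C5-geranyl tricyclic diketo ester from step 13
Product: 18 cage trione with C1–H (the target lacking the benzoyl group)
Conditions: LiN(SiMe3)2 (1.5 equiv), THF, −78 → 0 °C; AcOH quench at −78 °C
Reagents that add atoms: none
Why: Transannular Claisen condensation; the C2 ketone enolate (C1 is the only enolisable position left) attacks the C9 ester held above it, closing rings A and B, and C1 is fixed by the cage; with a lithium amide in THF the methoxide leaves as aggregated LiOMe, a poor nucleophile towards the hindered ketones at low temperature.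

Step 15
Reactants: 18 the cage trione from step 14; 19 benzoyl chloride
Product: 20 target CNP0168637.1
Conditions: lithium 2,2,6,6-tetramethylpiperidide (LiTMP, 2 equiv), THF, −78 °C; then 19, −78 °C → rt
Reagents that add atoms: none
Why: Bridgehead deprotonation and C-acylation, as established for bicyclo[3.3.1]nonane-2,4,9-trione derivatives of this natural product family; C1–H is the only acidic hydrogen, the amide has no β-hydrogen to reduce the ketones, and the configuration at C1 is fixed by the cage.

## Compound list

1 | methyl 3,3-dimethylpent-4-enoate | COC(=O)CC(C)(C)C=C | starting material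
2 | methyl 3,3-dimethyl-4-oxopentanoate | COC(=O)CC(C)(C)C(C)=O | intermediate
3 | methyl 3,3-dimethyl-4-{[(trifluoromethyl)sulfonyl]oxy}pent-4-enoate | COC(=O)CC(C)(C)C(=C)OS(=O)(=O)C(F)(F)F | intermediate
4 | 3,3-dimethylpent-4-en-1-ol | OCCC(C)(C)C=C | intermediate
5 | 5-chloro-3,3-dimethylpent-1-ene | ClCCC(C)(C)C=C | intermediate
6 | methyl (5E)-9-chloro-3,3,7,7-tetramethyl-4-methylidenenon-5-enoate | C=C(C(C)(C)CC(=O)OC)/C=C/C(C)(C)CCCl | intermediate
7 | methyl acetoacetate | COC(=O)CC(C)=O | starting material
8 | methyl 2-diazo-3-oxobutanoate | COC(=O)C(=[N+]=[N-])C(C)=O | intermediate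
9 | methyl 3-[(tert-butyldimethylsilyl)oxy]-2-diazobut-3-enoate | COC(=O)C(=[N+]=[N-])C(=C)O[Si](C)(C)C(C)(C)C | intermediate
10 | methyl (1R,2S)-1-{1-[(tert-butyldimethylsilyl)oxy]ethenyl}-2-[(1E)-5-chloro-3,3-dimethylpent-1-en-1-yl]-2-(4-methoxy-2-methyl-4-oxobutan-2-yl)cyclopropane-1-carboxylate | COC(=O)[C@]1(C(=C)O[Si](C)(C)C(C)(C)C)C[C@]1(/C=C/C(C)(C)CCCl)C(C)(C)CC(=O)OC | intermediate (not isolated)
11 | methyl (4R)-2-[(tert-butyldimethylsilyl)oxy]-4-(4-chloro-2-methylbutan-2-yl)-6-(4-methoxy-2-methyl-4-oxobutan-2-yl)cyclohepta-1,5-diene-1-carboxylate | COC(=O)C1=C(O[Si](C)(C)C(C)(C)C)C[C@@H](C(C)(C)CCCl)C=C(C(C)(C)CC(=O)OC)C1 | intermediate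
12 | methyl (4R)-4-(4-chloro-2-methylbutan-2-yl)-6-(4-methoxy-2-methyl-4-oxobutan-2-yl)-2-oxocyclohept-5-ene-1-carboxylate | COC(=O)C1C(=O)C[C@@H](C(C)(C)CCCl)C=C(C(C)(C)CC(=O)OC)C1 | intermediate
13 | methyl (8aS)-7-(4-methoxy-2-methyl-4-oxobutan-2-yl)-1,1-dimethyl-4-oxo-1,2,3,3a,4,5,6,8a-octahydroazulene-5-carboxylate | COC(=O)C1C(=O)C2CCC(C)(C)[C@H]2C=C(C(C)(C)CC(=O)OC)C1 | intermediate
14 | methyl (7R,8aS)-7-(4-methoxy-2-methyl-4-oxobutan-2-yl)-1,1-dimethyl-4-oxodecahydroazulene-5-carboxylate | COC(=O)C1C(=O)C2CCC(C)(C)[C@H]2C[C@@H](C(C)(C)CC(=O)OC)C1 | intermediate
15 | tricyclic diketo ester (rings C, D, E; C5–H) | COC(=O)C1C[C@H]2C[C@@H]3C(C)(C)CC[C@]3(C1=O)C(=O)CC2(C)C | intermediate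
16 | geranyl bromide | CC(C)=CCC/C(C)=C/CBr | starting material
17 | C5-geranyl tricyclic diketo ester | CC(C)=CCC/C(C)=C/C[C@@]1(C(=O)OC)C[C@H]2C[C@@H]3C(C)(C)CC[C@]3(C1=O)C(=O)CC2(C)C | intermediate
18 | cage trione with C1–H | CC(C)=CCC/C(C)=C/C[C@@]12C[C@H]3C[C@@H]4C(C)(C)CC[C@]4(C1=O)C(=O)[C@@H](C2=O)C3(C)C | intermediate
19 | benzoyl chloride | O=C(Cl)c1ccccc1 | starting material
20 | CNP0168637.1 | CC(C)=CCC/C(C)=C/C[C@@]12C[C@H]3C[C@@H]4C(C)(C)CC[C@]4(C1=O)C(=O)[C@@](C(=O)c1ccccc1)(C2=O)C3(C)C | target

## Step count and least certain steps

Total: 15 steps. Longest linear sequence: 11 steps (1 → 2 → 3 → 6 → 11 → 12 → 13 → 14 → 15 → 17 → 18 → 20; the branch through 4 and 5 is equally long).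

**Step 8 (key step).** The carbenoid may close the cyclopropane with the tert-alkyl group, not the alkenyl group, cis to the siloxyvinyl donor. That trans-divinyl isomer rearranges only after thermal ring opening, and one-centre epimerisation at C5 or at C7 then leads to enantiomeric cis isomers, so the enantiomeric purity at C12 would erode. The hindered C7 may also slow cyclopropanation enough for carbenoid dimerisation or vinylogous attack to compete. Any trans-divinylcyclopropane is therefore separated, not thermolysed.

Fallback: a smaller carbenoid, with the C4 oxygen added afterwards. It sets out from 8 and 6 and returns at 12. 8 is reduced (NaBH4, MeOH, 0 °C) to methyl 2-diazo-3-hydroxybutanoate F1, which is dehydrated (POCl3, Et3N, CH2Cl2, 0 °C) to methyl 2-diazobut-3-enoate F2. F2 is added at −78 °C to 6 and Rh2(S-DOSP)4 (dirhodium tetrakis[(S)-N-(4-dodecylbenzenesulfonyl)prolinate]) in hexanes, the best-established pairing for cis-selective cyclopropanation/Cope rearrangement, to give the cycloheptadiene ester F3. Copper-catalysed conjugate borylation of its enoate (CuCl, a bisphosphine, NaOtBu, bis(pinacolato)diboron, MeOH) gives the β-boryl ester F4. Oxidation with NaBO3 gives the β-hydroxy ester F5, and Dess–Martin oxidation gives 12.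

**Step 12.** The second equivalent of amide may remove a proton from the ester α-carbon C1 faster than from the hindered methine C3, and the seven-membered bridging acylation on the face that also carries C13 may be slow. The dianion would then be consumed by proton transfer or intermolecular condensation before it closes.

Fallback: alkylate first, so that a plain ketone enolate does the acylation. It sets out from 14 and returns at 17. 14 is C-geranylated with 16 (K2CO3, acetone) to the geranylated bicyclic keto diester F8. Here the configuration at C5 rests on axial attack anti to the C7 substituent on a flexible ring, which is less secure than in step 13. LiN(SiMe3)2 in THF then forms the C3 enolate of the now singly enolisable C4 ketone, which acylates onto the C2 ester to give 17. Under excess base this goes on to 18 as in step 14.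

**Step 14.** The liberated methoxide may add to C9, C2 or C4 of the non-enolisable trione, or the tetrahedral intermediate may revert, because no stabilised enolate pulls the condensation forward. The result would be ring-opening by retro-Claisen cleavage or incomplete closure.

Fallback: an acyl donor with a non-nucleophilic leaving group. It sets out from 17 and returns at 18. The methyl ester of 17 is cleaved at the methyl carbon with lithium propane-1-thiolate (DMPU, rt; SN2 dealkylation, no heating, so the β-keto carboxylate does not decarboxylate) to the C9 carboxylic acid F9. 1-Chloro-N,N,2-trimethylprop-1-en-1-amine (CH2Cl2, 0 °C) converts it into the acid chloride F10 under neutral conditions. Soft enolisation of the C2 ketone (MgBr2·OEt2, iPr2NEt, CH2Cl2) then gives irreversible C-acylation at C1 and 18.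

**Step 15.** The bridgehead C1–H lies close to the nodal planes of both flanking carbonyl groups, and the cage is more rigid than the bicyclic systems on which this deprotonation is known. Proton removal may therefore be too slow at low temperature, and at higher temperature the amide may instead add to a ketone and trigger cleavage.

Fallback: generate the C1 carbanion by halogen–metal exchange instead of deprotonation. It sets out from 15 and returns at 20. The dianion of 15 (LiN(SiMe3)2, 2.1 equiv, THF, −78 °C) is brominated at its more reactive ketone enolate carbon with CBr4 to the 1-bromo tricyclic diketo ester F11. C5-geranylation as in step 13 gives F12, and the Claisen closure as in step 14 gives the bridgehead bromide F13. Bromine–magnesium exchange (iPrMgCl·LiCl, THF, −78 °C) and addition of benzaldehyde give the carbinol F14, and Dess–Martin oxidation gives 20.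

**Step 11.** The alkene is trisubstituted and flanked by a quaternary carbon on one side and the C12/C13 array on the other. Hydrogenation may be slow enough for the double bond to migrate towards C12 on the metal surface, which would scramble C12, or for the C4 ketone to be reduced. Addition from the wrong face would give the C7 epimer, which then leads to the C12-epimeric cage.

Fallback: hydrogenate before the ketone is unmasked, with a homogeneous catalyst that does not isomerise. It sets out from 11 and returns at 14. 11 is hydrogenated with [Ir(cod)(PCy3)(py)]PF6 (H2, CH2Cl2) to the saturated silyl enol ether F6, again anti to the tert-alkyl group on C12. Desilylation as in step 9 gives the saturated chloro β-keto ester F7, and dianion alkylation as in step 10 gives 14. Any dianion that acylates at C2 before it alkylates is carried on to 15 by the same base.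

## Further compounds

F1 | step 8 | methyl 2-diazo-3-hydroxybutanoate (racemic) | COC(=O)C(=[N+]=[N-])C(C)O
F2 | step 8 | methyl 2-diazobut-3-enoate | COC(=O)C(=[N+]=[N-])C=C
F3 | step 8 | methyl (4R)-4-(4-chloro-2-methylbutan-2-yl)-6-(4-methoxy-2-methyl-4-oxobutan-2-yl)cyclohepta-1,5-diene-1-carboxylate | COC(=O)C1=CC[C@@H](C(C)(C)CCCl)C=C(C(C)(C)CC(=O)OC)C1
F4 | step 8 | methyl (4R)-4-(4-chloro-2-methylbutan-2-yl)-6-(4-methoxy-2-methyl-4-oxobutan-2-yl)-2-(4,4,5,5-tetramethyl-1,3,2-dioxaborolan-2-yl)cyclohept-5-ene-1-carboxylate (C4/C5 diastereomers) | COC(=O)C1C(B2OC(C)(C)C(C)(C)O2)C[C@@H](C(C)(C)CCCl)C=C(C(C)(C)CC(=O)OC)C1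
F5 | step 8 | methyl (4R)-4-(4-chloro-2-methylbutan-2-yl)-2-hydroxy-6-(4-methoxy-2-methyl-4-oxobutan-2-yl)cyclohept-5-ene-1-carboxylate (C4/C5 diastereomers) | COC(=O)C1C(O)C[C@@H](C(C)(C)CCCl)C=C(C(C)(C)CC(=O)OC)C1
F6 | step 11 | C7-saturated silyl enol ether (H7 and H12 cis) | COC(=O)C1=C(O[Si](C)(C)C(C)(C)C)C[C@@H](C(C)(C)CCCl)C[C@@H](C(C)(C)CC(=O)OC)C1
F7 | step 11 | C7-saturated chloro β-keto ester (H7 and H12 cis) | COC(=O)C1C(=O)C[C@@H](C(C)(C)CCCl)C[C@@H](C(C)(C)CC(=O)OC)C1
F8 | step 12 | C5-geranyl bicyclic keto diester (geranyl trans to the C7 chain; C3 undefined) | CC(C)=CCC/C(C)=C/C[C@@]1(C(=O)OC)C[C@H](C(C)(C)CC(=O)OC)C[C@@H]2C(C)(C)CCC2C1=O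
F9 | step 14 | C9 carboxylic acid corresponding to 17 | CC(C)=CCC/C(C)=C/C[C@@]1(C(=O)O)C[C@H]2C[C@@H]3C(C)(C)CC[C@]3(C1=O)C(=O)CC2(C)C
F10 | step 14 | C9 acid chloride corresponding to 17 | CC(C)=CCC/C(C)=C/C[C@@]1(C(Cl)=O)C[C@H]2C[C@@H]3C(C)(C)CC[C@]3(C1=O)C(=O)CC2(C)C
F11 | step 15 | 1-bromo tricyclic diketo ester (C1 and C5 undefined) | COC(=O)C1C[C@H]2C[C@@H]3C(C)(C)CC[C@]3(C1=O)C(=O)C(Br)C2(C)C
F12 | step 15 | 1-bromo C5-geranyl tricyclic diketo ester (C1 undefined) | CC(C)=CCC/C(C)=C/C[C@@]1(C(=O)OC)C[C@H]2C[C@@H]3C(C)(C)CC[C@]3(C1=O)C(=O)C(Br)C2(C)C
F13 | step 15 | cage trione with bromine at the bridgehead C1 | CC(C)=CCC/C(C)=C/C[C@@]12C[C@H]3C[C@@H]4C(C)(C)CC[C@]4(C1=O)C(=O)[C@@](Br)(C2=O)C3(C)C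
F14 | step 15 | cage trione with a hydroxy(phenyl)methyl group at C1 (carbinol centre undefined) | CC(C)=CCC/C(C)=C/C[C@@]12C[C@H]3C[C@@H]4C(C)(C)CC[C@]4(C1=O)C(=O)[C@@](C(O)c1ccccc1)(C2=O)C3(C)C
A1 | alternative 1 | cage trione with C1–H (identical with 18) | CC(C)=CCC/C(C)=C/C[C@@]12C[C@H]3C[C@@H]4C(C)(C)CC[C@]4(C1=O)C(=O)[C@@H](C2=O)C3(C)C
A2 | alternative 1 | ring B trimethylsilyl enol ether carrying the cyclopentane-1,1-dicarbonyl dichloride | CC(C)=CCC/C(C)=C/CC1=C(O[Si](C)(C)C)CC(C)(C)[C@@H](C1)C[C@@H]1C(C)(C)CCC1(C(Cl)=O)C(Cl)=O
A3 | alternative 2 | cis-fused rings D and E with the angular C4 ester | COC(=O)[C@]12CCC(C)(C)[C@H]1C[C@H](CCC(=O)OC)C(C)(C)CC2=O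
A4 | alternative 2 | cycloheptenone ester (ring D, C3=C12) | COC(=O)C1=CC[C@H](CCC(=O)OC)C(C)(C)CC1=O
A5 | alternative 2 | 3-methylbut-3-en-1-yl 4-methylbenzenesulfonate | C=C(C)CCOS(=O)(=O)c1ccc(C)cc1
A6 | alternative 3 | rings A, D and E with the enolised C4,C9-dione and the C5 geranyl group | CC(C)=CCC/C(C)=C/CC1=C(O)[C@]23CCC(C)(C)[C@H]2C[C@H](CCl)C(C)(C)[C@H](C1=O)C3=O
A7 | alternative 3 | methyl enol ether of the hydroazulenone (rings D and E) | COC1=C2CCC(C)(C)[C@H]2C[C@H](CCl)C(C)(C)C1
A8 | alternative 3 | geranylmalonyl dichloride | CC(C)=CCC/C(C)=C/CC(C(Cl)=O)C(Cl)=O
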